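Numbering: C1 = ester carbinol, C3=C4 and C7=C8 = the two Z olefins, C9 = free carbinol, C10 = CH(iPr). Cuts, in order: vanillate O–acyl bond at C1; C9–O (from C9–B); C1–H (from C1=O); then the ring bond C9–C10.
Enabling feature: at the ketone level C1(=O)–C10–C9–C8=C7 is a γ,δ-unsaturated ketone and both ring olefins are Z. The ten-membered carbocycle therefore maps onto an eight-membered 2-alkylidene-8-vinyl-oxocine (O plus C1–C7) that already holds C3=C4 as a cis olefin.
Forward: chain assembly on a tertiary carbinol → E enol ether (enol phosphate, Stille) → RCM to the oxocine → E vinylboronate → Claisen ring expansion 8 → 10 → C1 reduction, esterification, C–B oxidation.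
Stereochemistry: the only imported centre is that of (R)-2-methylglycidol (it becomes C7 and is consumed in the key step). It is transferred to C9/C10 through a chair with E,E termini. C1 follows by peripheral hydride attack. C3=C4 is Z by ring size and C7=C8 is Z by the tether.

Key step: step 10

Assumption: compounds 1, 3, 5, 9, 14 and 19 are taken as commercial; descriptor changes between 1/2 and within 17–22 come only from CIP priorities, not from any change in space.

Step 1
Reactants: 1 (R)-2-methylglycidol
Product: 2 (S)-tert-butyldimethyl[(2-methyloxiran-2-yl)methoxy]silane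
Conditions: TBSCl, imidazole, CH2Cl2, 0 °C → rt
Reagents that add atoms: tert-butyldimethylsilyl chloride, CC(C)(C)[Si](C)(C)Cl
Why: Imidazole-promoted O-silylation of the primary alcohol touches neither the epoxide nor its quaternary stereocentre.

Step 2
Reactants: 2 (S)-tert-butyldimethyl[(2-methyloxiran-2-yl)methoxy]silane; 3 allylmagnesium bromide
Product: 4 (2S)-1-(tert-butyldimethylsilyloxy)-2-methylhex-5-en-2-ol
Conditions: CuI (10 mol %), THF, −40 → 0 °C; aq. work-up
Reagents that add atoms: none
Why: Copper-catalysed Grignard opening of a 2,2-disubstituted epoxide is an SN2 attack at the unsubstituted CH2, so the C–O bond of the stereocentre stays intact and the tertiary carbinol keeps its configuration.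

Step 3
Reactants: 4 (2S)-1-(tert-butyldimethylsilyloxy)-2-methylhex-5-en-2-ol; 5 isovaleryl chloride
Product: 6 (2S)-1-(tert-butyldimethylsilyloxy)-2-methylhex-5-en-2-yl 3-methylbutanoate
Conditions: Et3N, DMAP (cat.), CH2Cl2, reflux
Reagents that add atoms: none
Why: DMAP-catalysed acyl transfer is the usual way to acylate a hindered tertiary alcohol, and no other nucleophilic group is present.

Step 4
Reactants: 6 (2S)-1-(tert-butyldimethylsilyloxy)-2-methylhex-5-en-2-yl 3-methylbutanoate
Product: 8 (1Z)-1-{[(2S)-1-(tert-butyldimethylsilyloxy)-2-methylhex-5-en-2-yl]oxy}-3-methylbut-1-en-1-yl diphenyl phosphate, via Z(O)-lithium enolate 7 (not isolated)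
Conditions: LDA, THF–DMPU (55:45), −78 °C; then (PhO)2P(O)Cl, −78 → 0 °C
Reagents that add atoms: diphenyl chlorophosphate, O=P(Cl)(Oc1ccccc1)Oc1ccccc1
Why: Ester enolisation by LDA in the strongly cation-solvating THF–DMPU medium runs through an open transition state that places isopropyl cis to OLi (away from the bulky tertiary alkoxy group), and low-temperature O-phosphorylation freezes this geometry as the (Z)-ketene acetal phosphate.

Step 5
Reactants: 8 (Z)-ketene acetal diphenyl phosphate; 9 tributyl(2-methylallyl)stannane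
Product: 10 tert-butyl({(2S)-2-[(4E)-2,6-dimethylhepta-1,4-dien-4-yl]oxy-2-methylhex-5-en-1-yl}oxy)dimethylsilane
Conditions: Pd(PPh3)4 (5 mol %), LiCl, THF, reflux
Reagents that add atoms: none
Why: Stille cross-coupling of a ketene acetal phosphate goes by oxidative addition into the C–OP bond and reductive elimination with retention, so methallyl takes the place cis to isopropyl (E enol ether), and the symmetric methallyl unit makes α- and γ-transfer equivalent.

Step 6
Reactants: 10 (E)-enol ether diene
Product: 11 (2E,4Z,8S)-8-[(tert-butyldimethylsilyloxy)methyl]-4,8-dimethyl-2-(2-methylpropylidene)-3,6,7,8-tetrahydro-2H-oxocine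
Conditions: (H2IMes)(PCy3)Cl2Ru=CHPh (5–10 mol %), 1,4-benzoquinone (cat.), toluene (2 mM), 80 °C
Reagents that add atoms: none
Why: Ring-closing metathesis joins the monosubstituted and the 1,1-disubstituted olefin (the trisubstituted enol ether is too hindered to engage), is helped by the quaternary carbinol carbon and the sp2 C2, and an eight-membered ring can hold the new trisubstituted olefin only as Z.

Step 7
Reactants: 11 silyl ether of the oxocine
Product: 12 [(2E,4Z,8S)-4,8-dimethyl-2-(2-methylpropylidene)-3,6,7,8-tetrahydro-2H-oxocin-8-yl]methanol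
Conditions: TBAF, THF, 0 °C → rt
Reagents that add atoms: none
Why: Fluoride-induced desilylation is neutral to basic and therefore safe for the acid-labile enol ether.

Step 8
Reactants: 12 oxocinyl methanol
Product: 13 (2E,4Z,8S)-4,8-dimethyl-2-(2-methylpropylidene)-3,6,7,8-tetrahydro-2H-oxocine-8-carbaldehyde
Conditions: TPAP (5 mol %), NMO, 4 Å MS, CH2Cl2, rt
Reagents that add atoms: none
Why: Ley–Griffith oxidation is non-acidic and stops at the aldehyde, and the product has no α-hydrogen, so the stereocentre cannot epimerise.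

Step 9
Reactants: 13 oxocine carbaldehyde; 14 bis[(pinacolato)boryl]methane
Product: 16 (2E,4Z,8S)-4,8-dimethyl-2-(2-methylpropylidene)-8-[(E)-2-(4,4,5,5-tetramethyl-1,3,2-dioxaborolan-2-yl)ethenyl]-3,6,7,8-tetrahydro-2H-oxocine, via lithiated diborylmethane 15 (not isolated)
Conditions: 14, LiTMP, THF, 0 °C; then 13, −78 °C → rt
Reagents that add atoms: none
Why: In this boron-Wittig olefination the lithiated geminal diboronate adds to the non-enolisable aldehyde and syn B–O elimination from the less crowded adduct gives the E vinylboronate, under Lewis-acid-free conditions that spare the enol ether.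

Step 10
Reactants: 16 (2E,4Z,8S)-2-alkylidene-8-[(E)-2-borylethenyl]oxocine
Product: 17 (3Z,7Z,9S,10S)-3,7-dimethyl-10-(propan-2-yl)-9-(4,4,5,5-tetramethyl-1,3,2-dioxaborolan-2-yl)cyclodeca-3,7-dien-1-one
Conditions: toluene (0.01 M), BHT (cat.), base-washed sealed tube, 130–150 °C
Reagents that add atoms: none
Why: On heating, 16 should undergo a concerted suprafacial [3,3]-sigmatropic (Claisen) shift in which the β-carbon of the exocyclic enol ether bonds to the boryl-bearing vinyl carbon while the endocyclic O1–C8 bond breaks, so that oxygen leaves the ring as the C1 carbonyl and three exocyclic carbons enter it (8 → 10). The closest known reaction types are the Claisen ring expansion of 2-methylene-6-vinyltetrahydropyrans to cyclooct-4-enones and the Claisen-type rearrangements of 3-boryl allylic systems to α-chiral allylboronates. The ten-membered ring is not closed end to end but by this two-atom enlargement through a bicyclo[5.3.1]-like chair transition state. C9 and C10 are set together: the (8S) carbinol centre decides which face of the vinylboronate is presented, and the E,E geometry puts Bpin and isopropyl both pseudo-equatorial, which in a chair gives the 9,10-syn pair. The step needs chair over boat and Z over E at the new C7=C8 bond; a geometric estimate puts the tether ends (C3 and C7 of the oxocine) about 3.6 Å apart only when C7 sits pseudo-axial on the carbinol carbon of a chair, against roughly 4.2–4.8 Å for the boat or E-olefin alternatives, which a five-atom chain holding a cis olefin cannot span comfortably. The Z,Z-1,5-diene formed cannot reach a chair Cope geometry and should survive the temperature.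

Step 11
Reactants: 17 ten-membered β-boryl ketone
Product: 18 (1R,3Z,7Z,9S,10S)-3,7-dimethyl-10-(propan-2-yl)-9-(4,4,5,5-tetramethyl-1,3,2-dioxaborolan-2-yl)cyclodeca-3,7-dien-1-ol
Conditions: DIBAL-H, CH2Cl2, −78 °C; Rochelle salt work-up
Reagents that add atoms: none
Why: Hydride should reach C1=O from the outer face of the medium ring (peripheral attack), because the inner face is covered by the transannular C7=C8 olefin in the conformer delivered by the rearrangement, which puts the C1–O bond syn to isopropyl and boron (1R), while the non-basic reagent at −78 °C avoids epimerisation at C10 and conjugation of C3=C4.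

Step 12
Reactants: 19 vanillic acid
Product: 20 4-acetoxy-3-methoxybenzoic acid
Conditions: Ac2O, pyridine, rt; then H2O
Reagents that add atoms: acetic anhydride, CC(=O)OC(C)=O
Why: O-acetylation of the phenol (any mixed anhydride is hydrolysed on aqueous work-up) masks it for the carbodiimide coupling.

Step 13
Reactants: 18 boryl cyclodecadienol; 20 4-acetoxy-3-methoxybenzoic acid
Product: 21 (1R,3Z,7Z,9S,10S)-3,7-dimethyl-10-(propan-2-yl)-9-(4,4,5,5-tetramethyl-1,3,2-dioxaborolan-2-yl)cyclodeca-3,7-dien-1-yl 4-acetoxy-3-methoxybenzoate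
Conditions: DCC, DMAP, CH2Cl2, rt
Reagents that add atoms: none
Why: Steglich esterification acylates the hindered secondary alcohol without breaking C1–O, so the configuration is kept, and it tolerates the allylic pinacol boronate.

Step 14
Reactants: 21 boryl acetylvanillate
Product: 22 (1R,3Z,7Z,9S,10R)-9-hydroxy-3,7-dimethyl-10-(propan-2-yl)cyclodeca-3,7-dien-1-yl 4-hydroxy-3-methoxybenzoate (target)
Conditions: NaBO3·4H2O, THF–H2O (1:1), rt
Reagents that add atoms: sodium perborate, [Na+].[O-]OB=O
Why: Perborate oxidation of the secondary allylic boronate is a 1,2-shift from boron to oxygen with retention and without allylic transposition (9S), and at this mild pH perhydroxide should also cleave the activated aryl acetate much faster than the hindered alkyl benzoate.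

Compound list
1 | (R)-2-methylglycidol | C[C@@]1(CO)CO1 | starting material
2 | (S)-tert-butyldimethyl[(2-methyloxiran-2-yl)methoxy]silane | C[C@@]1(CO[Si](C)(C)C(C)(C)C)CO1 | intermediate
3 | allylmagnesium bromide | C=CC[Mg]Br | starting material
4 | (2S)-1-(tert-butyldimethylsilyloxy)-2-methylhex-5-en-2-ol | C=CCC[C@](C)(O)CO[Si](C)(C)C(C)(C)C | intermediate
5 | isovaleryl chloride | CC(C)CC(=O)Cl | starting material
6 | (2S)-1-(tert-butyldimethylsilyloxy)-2-methylhex-5-en-2-yl 3-methylbutanoate | C=CCC[C@](C)(OC(=O)CC(C)C)CO[Si](C)(C)C(C)(C)C | intermediate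
7 | Z(O)-lithium enolate of 6 (isopropyl cis to OLi) | CC(C)/C=C(\[O-])O[C@@](C)(CCC=C)CO[Si](C)(C)C(C)(C)C.[Li+] | intermediate
8 | (1Z)-1-{[(2S)-1-(tert-butyldimethylsilyloxy)-2-methylhex-5-en-2-yl]oxy}-3-methylbut-1-en-1-yl diphenyl phosphate | CC(C)/C=C(\OP(=O)(Oc1ccccc1)Oc1ccccc1)O[C@@](C)(CCC=C)CO[Si](C)(C)C(C)(C)C | intermediate
9 | tributyl(2-methylallyl)stannane | C=C(C)C[Sn](CCCC)(CCCC)CCCC | starting material
10 | tert-butyl({(2S)-2-[(4E)-2,6-dimethylhepta-1,4-dien-4-yl]oxy-2-methylhex-5-en-1-yl}oxy)dimethylsilane | CC(C)/C=C(\CC(C)=C)O[C@@](C)(CCC=C)CO[Si](C)(C)C(C)(C)C | intermediate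
11 | (2E,4Z,8S)-8-[(tert-butyldimethylsilyloxy)methyl]-4,8-dimethyl-2-(2-methylpropylidene)-3,6,7,8-tetrahydro-2H-oxocine | CC(C)/C=C1\C/C(C)=C\CC[C@@](C)(CO[Si](C)(C)C(C)(C)C)O1 | intermediate
12 | [(2E,4Z,8S)-4,8-dimethyl-2-(2-methylpropylidene)-3,6,7,8-tetrahydro-2H-oxocin-8-yl]methanol | CC(C)/C=C1\C/C(C)=C\CC[C@@](C)(CO)O1 | intermediate
13 | (2E,4Z,8S)-4,8-dimethyl-2-(2-methylpropylidene)-3,6,7,8-tetrahydro-2H-oxocine-8-carbaldehyde | CC(C)/C=C1\C/C(C)=C\CC[C@@](C)(C=O)O1 | intermediate
14 | bis[(pinacolato)boryl]methane | CC1(C)OB(CB2OC(C)(C)C(C)(C)O2)OC1(C)C | starting material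
15 | lithiated diborylmethane | [Li]C(B1OC(C)(C)C(C)(C)O1)B1OC(C)(C)C(C)(C)O1 | intermediate
16 | (2E,4Z,8S)-4,8-dimethyl-2-(2-methylpropylidene)-8-[(E)-2-(4,4,5,5-tetramethyl-1,3,2-dioxaborolan-2-yl)ethenyl]-3,6,7,8-tetrahydro-2H-oxocine | CC(C)/C=C1\C/C(C)=C\CC[C@@](C)(/C=C/B2OC(C)(C)C(C)(C)O2)O1 | intermediate
17 | (3Z,7Z,9S,10S)-3,7-dimethyl-10-(propan-2-yl)-9-(4,4,5,5-tetramethyl-1,3,2-dioxaborolan-2-yl)cyclodeca-3,7-dien-1-one | O=C1C/C(C)=C\CC/C(C)=C\[C@H](B2OC(C)(C)C(C)(C)O2)[C@H]1C(C)C | intermediate
18 | (1R,3Z,7Z,9S,10S)-3,7-dimethyl-10-(propan-2-yl)-9-(4,4,5,5-tetramethyl-1,3,2-dioxaborolan-2-yl)cyclodeca-3,7-dien-1-ol | O[C@@H]1C/C(C)=C\CC/C(C)=C\[C@H](B2OC(C)(C)C(C)(C)O2)[C@H]1C(C)C | intermediate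
19 | vanillic acid | COc1cc(C(=O)O)ccc1O | starting material
20 | 4-acetoxy-3-methoxybenzoic acid | COc1cc(C(=O)O)ccc1OC(C)=O | intermediate
21 | (1R,3Z,7Z,9S,10S)-3,7-dimethyl-10-(propan-2-yl)-9-(4,4,5,5-tetramethyl-1,3,2-dioxaborolan-2-yl)cyclodeca-3,7-dien-1-yl 4-acetoxy-3-methoxybenzoate | COc1cc(C(=O)O[C@@H]2C/C(C)=C\CC/C(C)=C\[C@H](B3OC(C)(C)C(C)(C)O3)[C@H]2C(C)C)ccc1OC(C)=O | intermediate
22 | (1R,3Z,7Z,9S,10R)-9-hydroxy-3,7-dimethyl-10-(propan-2-yl)cyclodeca-3,7-dien-1-yl 4-hydroxy-3-methoxybenzoate | COc1cc(C(=O)O[C@@H]2C/C(C)=C\CC/C(C)=C\[C@H](O)[C@H]2C(C)C)ccc1O | target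

Total step count: 14. Longest linear sequence: 13 (steps 1–11, 13, 14).

Steps most likely to fail

Step 10. The boryl group is a π-acceptor at the bond-forming terminus and should slow the shift. At the temperature then needed, transannular allylboration of the new ketone, or leakage into the boat or E-olefin channels, may erode material and stereochemical fidelity. The fallback exchanges boron for an oxygen donor before the rearrangement. It sets out from 16: copper(II)-mediated Chan–Lam-type etherification with 4-methoxybenzyl alcohol (retention of the E geometry) would give the (E)-4-methoxybenzyl enol ether F1. Its 6-alkoxy donor should let the same ring expansion run well below 100 °C to the 9-(4-methoxybenzyloxy) ketone F2. DIBAL-H reduction would give the alcohol F3, Steglich esterification with 20 the ester F4, and DDQ cleavage the O-acetyl target F5. K2CO3/MeOH would then bring the sequence back at 22.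

Step 5. Oxidative addition into a hindered, acyclic and hydrolytically labile ketene acetal phosphate may be slow, and incomplete Z(O)-selectivity in step 4 or isomerisation on palladium may blur the enol ether geometry on which C10 depends. The fallback fixes the geometry by chelation and sets out from alcohol 4. Rh2(OAc)4-catalysed O–H insertion of 1-diazo-3-methylbutan-2-one would give the α-alkoxy ketone F6. Kinetic deprotonation at its OCH2 group and alkylation with methallyl bromide would give the branched ketone F7. Lithium-chelated enolisation towards the alkoxy carbon and trapping with N-(5-chloro-2-pyridyl)triflimide would give the enol triflate F8 (OTf cis to the ether oxygen). Palladium-catalysed formate reduction with retention would come back at 10.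

Step 11. The ketone may react through a ring conformer other than the one delivered by the rearrangement, which would mean poor facial selectivity in the hydride delivery. The fallback makes the sequence stereoconvergent and sets out from 17. The C1-epimeric alcohol F9, separated from 18, would be esterified with 20 under Mitsunobu conditions (inversion at C1) and so come back at 21.

Further compounds
F1 | step 10 | (2E,4Z,8S)-8-[(E)-2-(4-methoxybenzyloxy)ethenyl]-4,8-dimethyl-2-(2-methylpropylidene)-3,6,7,8-tetrahydro-2H-oxocine | CC(C)/C=C1\C/C(C)=C\CC[C@@](C)(/C=C/OCc2ccc(OC)cc2)O1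
F2 | step 10 | (3Z,7Z,9S,10R)-9-(4-methoxybenzyloxy)-3,7-dimethyl-10-(propan-2-yl)cyclodeca-3,7-dien-1-one | O=C1C/C(C)=C\CC/C(C)=C\[C@H](OCc2ccc(OC)cc2)[C@H]1C(C)C
F3 | step 10 | (1R,3Z,7Z,9S,10S)-9-(4-methoxybenzyloxy)-3,7-dimethyl-10-(propan-2-yl)cyclodeca-3,7-dien-1-ol | O[C@@H]1C/C(C)=C\CC/C(C)=C\[C@H](OCc2ccc(OC)cc2)[C@H]1C(C)C
F4 | step 10 | (1R,3Z,7Z,9S,10S)-9-(4-methoxybenzyloxy)-3,7-dimethyl-10-(propan-2-yl)cyclodeca-3,7-dien-1-yl 4-acetoxy-3-methoxybenzoate | COc1cc(C(=O)O[C@@H]2C/C(C)=C\CC/C(C)=C\[C@H](OCc3ccc(OC)cc3)[C@H]2C(C)C)ccc1OC(C)=O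
F5 | step 10 | (1R,3Z,7Z,9S,10R)-9-hydroxy-3,7-dimethyl-10-(propan-2-yl)cyclodeca-3,7-dien-1-yl 4-acetoxy-3-methoxybenzoate | COc1cc(C(=O)O[C@@H]2C/C(C)=C\CC/C(C)=C\[C@H](O)[C@H]2C(C)C)ccc1OC(C)=O
F6 | step 5 | 1-{[(2S)-1-(tert-butyldimethylsilyloxy)-2-methylhex-5-en-2-yl]oxy}-3-methylbutan-2-one | C=CCC[C@](C)(OCC(=O)C(C)C)CO[Si](C)(C)C(C)(C)C
F7 | step 5 | 4-{[(2S)-1-(tert-butyldimethylsilyloxy)-2-methylhex-5-en-2-yl]oxy}-2,6-dimethylhept-6-en-3-one (epimers at C4) | C=CCC[C@](C)(OC(CC(C)=C)C(=O)C(C)C)CO[Si](C)(C)C(C)(C)C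
F8 | step 5 | enol triflate of F7 with OTf cis to the ether oxygen and isopropyl cis to methallyl | CC(C)/C(OS(=O)(=O)C(F)(F)F)=C(\CC(C)=C)O[C@@](C)(CCC=C)CO[Si](C)(C)C(C)(C)C
F9 | step 11 | (1S,3Z,7Z,9S,10S)-3,7-dimethyl-10-(propan-2-yl)-9-(4,4,5,5-tetramethyl-1,3,2-dioxaborolan-2-yl)cyclodeca-3,7-dien-1-ol | O[C@H]1C/C(C)=C\CC/C(C)=C\[C@H](B2OC(C)(C)C(C)(C)O2)[C@H]1C(C)C
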